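**Plan**

- Cuts (ring atoms: C1 = stereocentre, C2 = methyl-bearing alkene carbon, C3 = alkene CH, C4 and C5 = CH2, C6 = CMe2): first the oleate C–O bond; then C2=C3 and C4–C5 of the cyclohexene together, which removes C3–C4 as a vinylphosphonium salt and leaves an acyclic δ-keto acid (acetyl on C1, CH2CO2H on C6); then that keto acid back to a 2-hydroxy-2-methylcyclopentanone (C–C cleavage), the C1–side-chain bond (conjugate addition to 2,4,4-trimethylcyclopentenone) and the terminal C=CH2 of a geraniol-derived triene (Wittig).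
- Enabling feature: the C2=C3 alkene carries its methyl on C2 and lies one CH2 (C4) away from the C5 methylene beside the quaternary C6, so a CH=CH2 unit can be set between a C5 radical (from a carboxyl group on C5) and a C2 methyl ketone. The carboxyl carbon is the carbonyl carbon of a temporary cyclopentanone that served to set C1 and leaves as CO2.
- Forward order: geraniol → silyl ether → allylic oxidation → enal → terminal diene; hydrozirconation and copper-catalysed asymmetric conjugate addition join chain and five-membered ring; α-hydroxylation and periodate cleavage open that ring; the decarboxylative radical addition/Wittig annulation closes the cyclohexene, the only ring of the target; desilylation and acylation finish.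
- Stereochemistry: the single stereocentre (ring C1, S) is set by the chiral ligand in the conjugate addition, and no bond to it is made or broken afterwards. Both chain E-alkenes come from geraniol and the E-selective allylic oxidation; the Z-alkene comes with oleoyl chloride.

Key step: step 8

Remark: the ring stereocentre is read from the SMILES as (S), and 2,4,4-trimethylcyclopent-2-en-1-one is taken to be a purchasable enone.

Abbreviations: TBS = tert-butyldimethylsilyl; R9 = (3E,7E)-9-[(tert-butyldimethylsilyl)oxy]-3,7-dimethylnona-3,7-dien-1-yl (side chain, attached through its C1).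

**Route**

Step 1
Reactants: 1 geraniol [(2E)-3,7-dimethylocta-2,6-dien-1-ol]
Product: 2 geranyl TBS ether [tert-butyl{[(2E)-3,7-dimethylocta-2,6-dien-1-yl]oxy}dimethylsilane]
Conditions: TBSCl (1.1 equiv), imidazole (1.5 equiv), DMF, 0 °C to rt
Reagents that add atoms: tert-butyldimethylsilyl chloride, CC(C)(C)[Si](C)(C)Cl
Why: Imidazole-promoted silyl ether formation masks the primary allylic alcohol for the organometallic and basic steps that follow; no stereocentre is formed.

Step 2
Reactants: 2 geranyl TBS ether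
Product: 3 (2E,6E)-8-[(tert-butyldimethylsilyl)oxy]-2,6-dimethylocta-2,6-dien-1-ol
Conditions: SeO2 (0.2 equiv), t-BuOOH (3 equiv), salicylic acid (0.1 equiv), CH2Cl2, rt
Reagents that add atoms: tert-butyl hydroperoxide, CC(C)(C)OO
Why: Riley allylic oxidation (ene reaction then [2,3]-sigmatropic shift) should attack the electron-richer terminal trisubstituted alkene at its (E)-methyl group, so the new CH2OH is trans to the chain and both alkenes stay E.

Step 3
Reactants: 3 (2E,6E)-8-[(tert-butyldimethylsilyl)oxy]-2,6-dimethylocta-2,6-dien-1-ol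
Product: 4 (2E,6E)-8-[(tert-butyldimethylsilyl)oxy]-2,6-dimethylocta-2,6-dienal
Conditions: MnO2 (15 equiv), CH2Cl2, rt
Reagents that add atoms: none
Why: MnO2 oxidation is selective for the allylic alcohol and should give the enal without change of alkene geometry.

Step 4
Reactants: 4 (2E,6E)-8-[(tert-butyldimethylsilyl)oxy]-2,6-dimethylocta-2,6-dienal
Product: 5 tert-butyl{[(2E,6E)-3,7-dimethylnona-2,6,8-trien-1-yl]oxy}dimethylsilane
Conditions: Ph3PCH3Br (1.3 equiv), KN(SiMe3)2 (1.25 equiv), THF, 0 °C; then 4, −78 to 0 °C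
Reagents that add atoms: methyltriphenylphosphonium bromide, C[P+](c1ccccc1)(c1ccccc1)c1ccccc1.[Br-]
Why: Wittig methylenation of the aldehyde adds the last chain carbon and gives a 2-substituted terminal 1,3-diene; the existing E-alkenes are not touched.

Step 5
Reactants: 5 tert-butyl{[(2E,6E)-3,7-dimethylnona-2,6,8-trien-1-yl]oxy}dimethylsilane; 6 2,4,4-trimethylcyclopent-2-en-1-one
Product: 9 (2RS,3R)-3-R9-2,4,4-trimethylcyclopentan-1-one, via alkylzirconocene chloride 7 (not isolated), via zirconium enolate 8 (not isolated)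
Conditions: Cp2Zr(H)Cl (1.05 equiv), CH2Cl2, rt; then 6 (1.3 equiv), (CuOTf)2·C6H6 (5 mol %), (1,1'-binaphthyl-2,2'-diyl) N,N-bis(1-phenylethyl)phosphoramidite (11 mol %, the antipode that leads to 3R), Et2O, rt; H2O
Reagents that add atoms: none
Why: Hydrozirconation should add Zr–H across the terminal, least hindered double bond of the diene to give the primary homoallylic alkylzirconocene, which is transferred to copper and adds to C3 of the enone (copper-catalysed asymmetric conjugate addition); the chiral phosphoramidite selects the enone face and so sets C3 as R, while the C2 epimers are of no consequence.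

Step 6
Reactants: 9 (2RS,3R)-3-R9-2,4,4-trimethylcyclopentan-1-one
Product: 11 (2RS,3S)-2-hydroxy-3-R9-2,4,4-trimethylcyclopentan-1-one, via tertiary hydroperoxide 10 (not isolated)
Conditions: KOtBu (1.5 equiv), P(OEt)3 (2 equiv), O2 (1 atm), THF/t-BuOH, −20 °C; AcOH
Reagents that add atoms: dioxygen, O=O
Why: Base-mediated enolate autoxidation with in situ phosphite reduction of the hydroperoxide should oxygenate the more substituted enolate at the tertiary C2; C2 becomes a ketone in step 7, so its configuration does not matter, and C3 is β to the carbonyl and cannot epimerise.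

Step 7
Reactants: 11 (2RS,3S)-2-hydroxy-3-R9-2,4,4-trimethylcyclopentan-1-one
Product: 12 (4S)-3,3-dimethyl-5-oxo-4-R9-hexanoic acid
Conditions: NaIO4 (2 equiv), THF/H2O, rt
Reagents that add atoms: sodium periodate, [Na+].[O-]I(=O)(=O)=O
Why: Malaprade-type periodate cleavage of the α-ketol breaks the C1–C2 bond of the cyclopentanone to give the methyl ketone and the carboxylic acid under near-neutral conditions, so the stereocentre (now α to the ketone) should not epimerise and the alkenes and silyl ether are untouched.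

Step 8
Reactants: 12 (4S)-3,3-dimethyl-5-oxo-4-R9-hexanoic acid; 13 vinyltriphenylphosphonium bromide
Product: 16 tert-butyl({(2E,6E)-3,7-dimethyl-9-[(1S)-2,6,6-trimethylcyclohex-2-en-1-yl]nona-2,6-dien-1-yl}oxy)dimethylsilane, via caesium carboxylate 14 (not isolated), via phosphonium ylide 15 (not isolated)
Conditions: Cs2CO3 (0.5 equiv), MeOH, rt, then evaporation to dryness; 13 (2 equiv), [Ir(dF(CF3)ppy)2(dtbbpy)]PF6 (2 mol %), 4 Å molecular sieves, degassed DMSO, 450 nm LEDs, slow argon sweep, 25 °C
Reagents that add atoms: none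
Why: Proposed new method: oxidation of carboxylate 14 by the photoexcited iridium complex and loss of CO2 should give the primary C5 radical, which adds to the CH2 terminus of the electron-poor alkene of 13 (Giese addition, C4–C5 bond); the α-phosphonio radical is then reduced by the reduced photocatalyst to the non-stabilised ylide 15 (radical–polar crossover, redox-neutral overall), which attacks the C2 methyl ketone and collapses through an oxaphosphetane to the C2=C3 alkene and Ph3PO (intramolecular Wittig). The closest known reaction types are the Schweizer annulation, in which a carbanion adds to vinyltriphenylphosphonium bromide and the resulting ylide closes by Wittig olefination, and photoredox decarboxylative Giese additions that end in a radical–polar crossover. The cyclohexene is the only ring closed; it closes in the polar half by 6-exo-trig attack of the ylide carbon C3 on the ketone carbon C2, so the alkene is endocyclic, cis by ring size, and fixed between C2 and C3 with the methyl on C2. No stereocentre is created, and C1 should be kept because no bond to it is made or broken and the ylide is a weaker base than a ketone enolate, so it should not enolise the hindered ketone towards the tertiary C1–H. The step needs the intermolecular radical addition to outrun 1,5-hydrogen transfer from the allylic CH2 of the side chain, and the olefination to outrun capture of the ylide by protons or CO2; the excess of the cationic, strongly electrophilic alkene, the dry aprotic medium with a preformed carboxylate, and the argon sweep are meant to secure this. The trisubstituted chain alkenes and the silyl ether lie outside the redox window of the catalyst.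

Step 9
Reactants: 16 tert-butyl({(2E,6E)-3,7-dimethyl-9-[(1S)-2,6,6-trimethylcyclohex-2-en-1-yl]nona-2,6-dien-1-yl}oxy)dimethylsilane
Product: 17 (2E,6E)-3,7-dimethyl-9-[(1S)-2,6,6-trimethylcyclohex-2-en-1-yl]nona-2,6-dien-1-ol
Conditions: Bu4NF (1.2 equiv), THF, 0 °C to rt
Reagents that add atoms: none
Why: Fluoride-induced Si–O cleavage frees the primary allylic alcohol under conditions that leave the alkenes and the stereocentre untouched.

Step 10
Reactants: 17 (2E,6E)-3,7-dimethyl-9-[(1S)-2,6,6-trimethylcyclohex-2-en-1-yl]nona-2,6-dien-1-ol; 18 oleoyl chloride [(9Z)-octadec-9-enoyl chloride]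
Product: 19 (2E,6E)-3,7-dimethyl-9-[(1S)-2,6,6-trimethylcyclohex-2-en-1-yl]nona-2,6-dien-1-yl (9Z)-octadec-9-enoate
Conditions: pyridine (2 equiv), DMAP (0.05 equiv), CH2Cl2, 0 °C to rt
Reagents that add atoms: none
Why: DMAP-catalysed acylation of the primary allylic alcohol by the acid chloride should give the ester without isomerising the Z-alkene or any other centre.

**Compound list**

1 | geraniol, (2E)-3,7-dimethylocta-2,6-dien-1-ol | CC(C)=CCC/C(C)=C/CO | starting material
2 | tert-butyl{[(2E)-3,7-dimethylocta-2,6-dien-1-yl]oxy}dimethylsilane | CC(C)=CCC/C(C)=C/CO[Si](C)(C)C(C)(C)C | intermediate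
3 | (2E,6E)-8-[(tert-butyldimethylsilyl)oxy]-2,6-dimethylocta-2,6-dien-1-ol | OC/C(C)=C/CC/C(C)=C/CO[Si](C)(C)C(C)(C)C | intermediate
4 | (2E,6E)-8-[(tert-butyldimethylsilyl)oxy]-2,6-dimethylocta-2,6-dienal | O=C/C(C)=C/CC/C(C)=C/CO[Si](C)(C)C(C)(C)C | intermediate
5 | tert-butyl{[(2E,6E)-3,7-dimethylnona-2,6,8-trien-1-yl]oxy}dimethylsilane | C=C/C(C)=C/CC/C(C)=C/CO[Si](C)(C)C(C)(C)C | intermediate
6 | 2,4,4-trimethylcyclopent-2-en-1-one | CC1=CC(C)(C)CC1=O | starting material
7 | chlorobis(cyclopentadienyl)[(3E,7E)-9-[(tert-butyldimethylsilyl)oxy]-3,7-dimethylnona-3,7-dien-1-yl]zirconium | Cl[Zr](CC/C(C)=C/CC/C(C)=C/CO[Si](C)(C)C(C)(C)C)(C1C=CC=C1)C1C=CC=C1 | intermediate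
8 | chlorobis(cyclopentadienyl)zirconium enolate of 9 (O–Zr on C1, C1=C2 double bond, C3 configured as in 9) | CC1=C(O[Zr](Cl)(C2C=CC=C2)C2C=CC=C2)CC(C)(C)[C@@H]1CC/C(C)=C/CC/C(C)=C/CO[Si](C)(C)C(C)(C)C | intermediate
9 | (2RS,3R)-3-[(3E,7E)-9-[(tert-butyldimethylsilyl)oxy]-3,7-dimethylnona-3,7-dien-1-yl]-2,4,4-trimethylcyclopentan-1-one | CC1C(=O)CC(C)(C)[C@@H]1CC/C(C)=C/CC/C(C)=C/CO[Si](C)(C)C(C)(C)C | intermediate
10 | (2RS,3S)-2-hydroperoxy-3-[(3E,7E)-9-[(tert-butyldimethylsilyl)oxy]-3,7-dimethylnona-3,7-dien-1-yl]-2,4,4-trimethylcyclopentan-1-one | CC1(OO)C(=O)CC(C)(C)[C@@H]1CC/C(C)=C/CC/C(C)=C/CO[Si](C)(C)C(C)(C)C | intermediate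
11 | (2RS,3S)-2-hydroxy-3-[(3E,7E)-9-[(tert-butyldimethylsilyl)oxy]-3,7-dimethylnona-3,7-dien-1-yl]-2,4,4-trimethylcyclopentan-1-one | CC1(O)C(=O)CC(C)(C)[C@@H]1CC/C(C)=C/CC/C(C)=C/CO[Si](C)(C)C(C)(C)C | intermediate
12 | (4S)-4-[(3E,7E)-9-[(tert-butyldimethylsilyl)oxy]-3,7-dimethylnona-3,7-dien-1-yl]-3,3-dimethyl-5-oxohexanoic acid | CC(=O)[C@@H](CC/C(C)=C/CC/C(C)=C/CO[Si](C)(C)C(C)(C)C)C(C)(C)CC(=O)O | intermediate
13 | vinyltriphenylphosphonium bromide, ethenyl(triphenyl)phosphonium bromide | C=C[P+](c1ccccc1)(c1ccccc1)c1ccccc1.[Br-] | starting material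
14 | caesium (4S)-4-[(3E,7E)-9-[(tert-butyldimethylsilyl)oxy]-3,7-dimethylnona-3,7-dien-1-yl]-3,3-dimethyl-5-oxohexanoate | CC(=O)[C@@H](CC/C(C)=C/CC/C(C)=C/CO[Si](C)(C)C(C)(C)C)C(C)(C)CC(=O)[O-].[Cs+] | intermediate
15 | (3S)-3-[(3E,7E)-9-[(tert-butyldimethylsilyl)oxy]-3,7-dimethylnona-3,7-dien-1-yl]-4,4-dimethyl-7-(triphenyl-λ5-phosphanylidene)heptan-2-one | CC(=O)[C@@H](CC/C(C)=C/CC/C(C)=C/CO[Si](C)(C)C(C)(C)C)C(C)(C)CCC=P(c1ccccc1)(c1ccccc1)c1ccccc1 | intermediate
16 | tert-butyl({(2E,6E)-3,7-dimethyl-9-[(1S)-2,6,6-trimethylcyclohex-2-en-1-yl]nona-2,6-dien-1-yl}oxy)dimethylsilane | CC(C)(C)[Si](C)(C)OC/C=C(\C)CC/C=C(\C)CC[C@@H]1C(C)=CCCC1(C)C | intermediate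
17 | (2E,6E)-3,7-dimethyl-9-[(1S)-2,6,6-trimethylcyclohex-2-en-1-yl]nona-2,6-dien-1-ol | OC/C=C(\C)CC/C=C(\C)CC[C@@H]1C(C)=CCCC1(C)C | intermediate
18 | oleoyl chloride, (9Z)-octadec-9-enoyl chloride | CCCCCCCC/C=C\CCCCCCCC(=O)Cl | starting material
19 | (2E,6E)-3,7-dimethyl-9-[(1S)-2,6,6-trimethylcyclohex-2-en-1-yl]nona-2,6-dien-1-yl (9Z)-octadec-9-enoate | CCCCCCCC/C=C\CCCCCCCC(=O)OC/C=C(\C)CC/C=C(\C)CC[C@@H]1C(C)=CCCC1(C)C | target

**Step count and risks**

Total steps: 10. Longest linear sequence: 10 (from geraniol).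

Steps most likely to fail:

1. Step 8 (proposed new method). The primary carboxylate may be oxidised too slowly, the C5 radical may be lost by 1,5-hydrogen transfer from the allylic CH2 of the side chain, the ylide may be intercepted by CO2 or stray protons before it olefinates, or C1 may partly epimerise. The fallback uses known chemistry (lactone-enolate Ireland–Claisen ring contraction followed by Barton decarboxylation), sets out from 12 and comes back at 16. Compound 12 is treated with CH2=CHMgBr/CeCl3 (THF, −78 °C) to give the tertiary allylic hydroxy acid F1, which is lactonised (EDC·HCl, DMAP) to the 6-ethenyl δ-lactone F2. LiN(iPr)2 and Me3SiCl/Et3N (THF, −78 °C) give the trimethylsilyl ketene acetal F3, which on heating in toluene should rearrange through a boat [3,3] transition state to the trimethylsilyl ester F4; here C4–C5 is made and the C2=C3 alkene appears in the same event, with C1 never α to a carbonyl. Hydrolysis gives the cyclohexenecarboxylic acid F5, and its carboxyl on C5 is removed by Barton decarboxylation through the N-acyloxy-2-thiopyridone F6 (t-BuSH, visible light) to give 16.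

2. Step 5. The α-methyl, γ-quaternary enone may react sluggishly with the alkylcopper species, or the catalyst may discriminate its faces poorly. The fallback sets out from 7 (made from 5 as in step 5) and comes back at 9. Compound 7 is added under the same copper catalysis to the less hindered 4,4-dimethylcyclopent-2-en-1-one in the presence of Me3SiCl, which traps the enolate as the trimethylsilyl enol ether F7. MeLi (THF, 0 °C) regenerates the regiodefined lithium enolate F8, and MeI then places the methyl group on C2 to give 9.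

3. Step 6. Oxygenation may occur at the wrong α-carbon (C5), or the ketol may be oxidised further. The fallback sets out from 7 and 6 and comes back at 11. The conjugate addition of step 5 is run with Me3SiCl so that the enolate is trapped as the tetrasubstituted trimethylsilyl enol ether F9. MeLi gives the lithium enolate F10 with the double bond fixed between C1 and C2 of the cyclopentane, and 2-(phenylsulfonyl)-3-phenyloxaziridine hydroxylates it at C2 to give 11.

**Further compounds**

F1 | step 8 | hydroxy acid: 12 with the ketone converted into C(OH)(CH3)(CH=CH2), carbinol epimers, chain-bearing carbon as in 12 | C=CC(C)(O)[C@@H](CC/C(C)=C/CC/C(C)=C/CO[Si](C)(C)C(C)(C)C)C(C)(C)CC(=O)O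
F2 | step 8 | 6-ethenyl-4,4,6-trimethyl-5-R9-oxan-2-one, C6 epimers, C5 as in 12 | C=CC1(C)OC(=O)CC(C)(C)[C@@H]1CC/C(C)=C/CC/C(C)=C/CO[Si](C)(C)C(C)(C)C
F3 | step 8 | trimethylsilyl ketene acetal of F2 | C=CC1(C)OC(O[Si](C)(C)C)=CC(C)(C)[C@@H]1CC/C(C)=C/CC/C(C)=C/CO[Si](C)(C)C(C)(C)C
F4 | step 8 | trimethylsilyl 4,6,6-trimethyl-5-R9-cyclohex-3-ene-1-carboxylate, C1 epimers, C5 as in 16 | C[Si](C)(C)OC(=O)C1CC=C(C)[C@@H](CC/C(C)=C/CC/C(C)=C/CO[Si](C)(C)C(C)(C)C)C1(C)C
F5 | step 8 | 4,6,6-trimethyl-5-R9-cyclohex-3-ene-1-carboxylic acid, C1 epimers, C5 as in 16 | OC(=O)C1CC=C(C)[C@@H](CC/C(C)=C/CC/C(C)=C/CO[Si](C)(C)C(C)(C)C)C1(C)C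
F6 | step 8 | 2-thioxopyridin-1(2H)-yl ester of F5 | S=C1C=CC=CN1OC(=O)C1CC=C(C)[C@@H](CC/C(C)=C/CC/C(C)=C/CO[Si](C)(C)C(C)(C)C)C1(C)C
F7 | step 5 | 3-R9-4,4-dimethyl-1-(trimethylsilyloxy)cyclopent-1-ene, C3 as in 9 | C[Si](C)(C)OC1=C[C@@H](CC/C(C)=C/CC/C(C)=C/CO[Si](C)(C)C(C)(C)C)C(C)(C)C1
F8 | step 5 | lithium enolate corresponding to F7 | [Li]OC1=C[C@@H](CC/C(C)=C/CC/C(C)=C/CO[Si](C)(C)C(C)(C)C)C(C)(C)C1
F9 | step 6 | 3-R9-2,4,4-trimethyl-1-(trimethylsilyloxy)cyclopent-1-ene, C3 as in 9 | CC1=C(O[Si](C)(C)C)CC(C)(C)[C@@H]1CC/C(C)=C/CC/C(C)=C/CO[Si](C)(C)C(C)(C)C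
F10 | step 6 | lithium enolate corresponding to F9 | CC1=C(O[Li])CC(C)(C)[C@@H]1CC/C(C)=C/CC/C(C)=C/CO[Si](C)(C)C(C)(C)C
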